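**Plan**

- Feature used: C3 and C7 (and, mirrored, C22 and C18) are methyl-bearing CH centres, each bonded to the substituted carbon of a 1,1-disubstituted alkene (C2=C1H2, C6=CH2, C23=C24H2, C19=CH2). The only rings are the two oxiranes O–C10–C11 and O–C14–C15, so the carbon skeleton is an open chain.
- Cuts: both oxirane C–O pairs back to the 10E and 14E alkenes; C12–C13 (allyl bromide plus allyl sulfone); C3–CH3 and C7–CH3 together by a twofold SN2' methylation of a bis(allylic chloride); C2=C3 (Wittig) and C6=C7 (Horner–Wadsworth–Emmons) back to one geraniol-derived aldehyde.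
- Forward: geraniol → aldehyde 4 → ester acetal 8 (branch point). Left half: 8 → dichloride 14 → 16 in one double methylation. Right half: the same operations from 8, one site at a time. The halves are joined at C12–C13, the sulfone is removed, and the two oxirane rings are closed last on the hexaene.
- Stereochemistry: C3, C7 and C18 come from one enantiomer of a copper-bound phosphoramidite, C22 from its mirror image. Alkene geometries come from geraniol, the two olefinations and stereoretentive substitutions. C10, C11, C14 and C15 come from the L-fructose-derived Shi ketone.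

Key step: step 10

Numbering and abbreviations: atoms carry the numbers of the C24 chain of the target (C1 = CH2 of the left isopropenyl group, C24 = CH2 of the right one). TBDPS = tert-butyldiphenylsilyl. Lig = (Sa,S,S)-phosphoramidite from 2,2'-binaphthol and bis[(S)-1-(2-methoxyphenyl)ethyl]amine; ent-Lig = its (Ra,R,R) mirror image.

Assumption: Lig on copper is taken to deliver methyl to the Re face of the alkene CH carbon (vinyl carbon → chain carbon → H clockwise), which gives R at C3, C7 and C18; if the sense of induction is the opposite, Lig and ent-Lig change places and nothing else changes.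

**Route**

Step 1
Reactants: 1 geraniol
Product: 2 geranyl TBDPS ether
Conditions: TBDPSCl, imidazole, DMF, 0 °C to rt
Reagents that add atoms: tert-butyl(chloro)diphenylsilane, CC(C)(C)[Si](Cl)(c1ccccc1)c1ccccc1
Why: Imidazole-promoted silylation of a primary allylic alcohol is routine, and the TBDPS ether is chosen because it has to survive periodic acid in step 3 and aqueous acid in steps 6 and 16.

Step 2
Reactants: 2 geranyl TBDPS ether
Product: 3 6,7-epoxygeranyl TBDPS ether (racemic)
Conditions: mCPBA, NaHCO3, CH2Cl2, −20 to 0 °C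
Reagents that add atoms: 3-chloroperbenzoic acid, OOC(=O)c1cccc(Cl)c1
Why: Prilezhaev epoxidation goes to the more electron-rich distal alkene, since the 2,3-alkene is deactivated by the allylic oxygen and shielded by the silyl group, and the missing enantiocontrol is of no consequence because the oxirane carbons are cleaved apart in step 3.

Step 3
Reactants: 3 6,7-epoxygeranyl TBDPS ether
Product: 4 (4E)-6-(TBDPS-oxy)-4-methylhex-4-enal
Conditions: H5IO6, THF/H2O, 0 °C
Reagents that add atoms: none
Why: Periodic acid hydrolyses the epoxide to the glycol and cleaves it in the same flask (Malaprade-type glycol cleavage), leaving the former C6 of geraniol as the aldehyde and releasing the gem-dimethyl carbon as acetone.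

Step 4
Reactants: 5 triethyl phosphonoacetate; 6 2-(2-bromoethyl)-1,3-dioxolane
Product: 7 ethyl 2-(diethoxyphosphoryl)-4-(1,3-dioxolan-2-yl)butanoate
Conditions: NaH, DMSO, rt to 60 °C, 5 in excess
Reagents that add atoms: none
Why: C-alkylation of the sodium salt of a phosphonoacetate by a primary bromide (SN2) is standard in a dipolar aprotic solvent, and the excess of 5 should hold back dialkylation.

Step 5
Reactants: 4 (4E)-6-(TBDPS-oxy)-4-methylhex-4-enal; 7 ethyl 2-(diethoxyphosphoryl)-4-(1,3-dioxolan-2-yl)butanoate
Product: 8 ester acetal, ethyl (2E,6E)-8-(TBDPS-oxy)-2-[2-(1,3-dioxolan-2-yl)ethyl]-6-methylocta-2,6-dienoate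
Conditions: NaH, THF, 0 °C; then 4, 0 °C to rt; E isomer purified by chromatography
Reagents that add atoms: none
Why: Horner–Wadsworth–Emmons olefination of an unbranched aldehyde with an α-alkyl phosphonoacetate under equilibrating conditions should favour the E enoate (ester trans to the chain), and the minor Z isomer is removed here because alkene geometry at this bond later decides the configuration at C7 and C18.

Step 6
Reactants: 8 ester acetal
Product: 9 ester aldehyde, ethyl (2E,6E)-8-(TBDPS-oxy)-6-methyl-2-(3-oxopropyl)octa-2,6-dienoate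
Conditions: 1 M HCl, THF, rt
Reagents that add atoms: water, O
Why: Acid-catalysed acetal hydrolysis frees the aldehyde, while the TBDPS ether and the enoate are stable to dilute aqueous acid at room temperature.

Step 7
Reactants: 9 ester aldehyde; 10 ethyl 2-(triphenylphosphoranylidene)propanoate
Product: 11 diester, ethyl (2E,6E,10E)-6-(ethoxycarbonyl)-2,10-dimethyl-12-(TBDPS-oxy)dodeca-2,6,10-trienoate
Conditions: toluene, 60 °C
Reagents that add atoms: none
Why: Wittig olefination with a stabilised α-methyl ylide gives the E trisubstituted enoate reliably and needs no base, so the existing enoate and the silyl ether are untouched.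

Step 8
Reactants: 11 diester
Product: 12 diol, (2E,6E,10E)-6-(hydroxymethyl)-2,10-dimethyl-12-(TBDPS-oxy)dodeca-2,6,10-trien-1-ol
Conditions: i-Bu2AlH (excess), CH2Cl2, −78 °C; aqueous potassium sodium tartrate
Reagents that add atoms: none
Why: 1,2-Reduction of α,β-unsaturated esters to allylic alcohols by i-Bu2AlH at low temperature leaves alkene geometry and the silyl ether intact.

Step 9
Reactants: 12 diol
Product: 14 bis(allylic chloride), (2E,6E,10E)-1-chloro-6-(chloromethyl)-2,10-dimethyl-12-(TBDPS-oxy)dodeca-2,6,10-triene, via bis-mesylate 13 (not isolated)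
Conditions: MsCl, 2,4,6-collidine, LiCl, DMF, 0 °C
Reagents that add atoms: lithium chloride, [Li+].[Cl-]; methanesulfonyl chloride, CS(=O)(=O)Cl (chloride only)
Why: Mesylation followed by SN2 displacement with chloride in DMF at 0 °C converts primary allylic alcohols into the chlorides without allylic transposition or E/Z isomerisation.

Step 10
Reactants: 14 bis(allylic chloride); 15 methylmagnesium bromide
Product: 16 left-half silyl ether, (3R,7R,10E)-12-(TBDPS-oxy)-2,3,7,10-tetramethyl-6-methylidenedodeca-1,10-diene
Conditions: CuBr·SMe2 (6 mol %), Lig (7 mol %), CH2Cl2, −78 °C; MeMgBr (Et2O solution, 2.5 equiv) added slowly by syringe pump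
Reagents that add atoms: methylmagnesium bromide, C[Mg]Br (second equivalent of 15)
Why: The methylcuprate of monovalent copper formed from CuBr·SMe2, Lig and 15 coordinates each allylic alkene on the face anti to its C–Cl bond and adds oxidatively to a γ-bound σ-allyl species of trivalent copper; reductive elimination, which under slow Grignard addition at −78 °C outruns σ–π–σ equilibration, then puts methyl on C3 and on C7 and leaves the alkenes at C1=C2 and C6=CH2, so that two equivalents of 15 are consumed, one per C–Cl bond. The closest known reaction type is the copper-catalysed enantioselective allylic alkylation (SN2') of 2-substituted E allylic chlorides with Grignard reagents and phosphoramidite ligands, used here at two such sites of one molecule. No ring is closed. Both new stereocentres are set by the ligand on copper: the two sites have the same E geometry (CH2Cl trans to the chain) and the same substitution pattern, so one ligand enantiomer should deliver methyl to the Re face of both and give R at C3 and at C7, with the doubly mismatched enantiomer statistically negligible. The step needs SN2' over SN2 regioselectivity and face selectivity, which are secured by the chloride leaving group, the non-coordinating solvent and the geometric purity of the (2E,6E) substrate fixed in steps 5 and 7. The allylic silyl ether at C12 and the C10=C11 alkene are not activated for substitution and stay as spectators.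

Step 11
Reactants: 16 left-half silyl ether
Product: 17 left-half allylic alcohol, (2E,6R,10R)-3,6,10,11-tetramethyl-7-methylidenedodeca-2,11-dien-1-ol
Conditions: Bu4NF, THF, 0 °C to rt
Reagents that add atoms: none
Why: Fluoride-mediated desilylation cleaves the Si–O bond and touches neither the alkenes nor the two allylic stereocentres.

Step 12
Reactants: 17 left-half allylic alcohol
Product: 18 left-half allylic bromide, (2E,6R,10R)-1-bromo-3,6,10,11-tetramethyl-7-methylidenedodeca-2,11-diene
Conditions: CBr4, PPh3, CH2Cl2, 0 °C; used without storage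
Reagents that add atoms: carbon tetrabromide, BrC(Br)(Br)Br
Why: The Appel reaction replaces the primary allylic hydroxyl by bromide in an SN2 step under neutral conditions, so no HBr adds to the 1,1-disubstituted alkenes and the 10E geometry is kept.

Step 13
Reactants: 8 ester acetal
Product: 19 allylic alcohol acetal, (2E,6E)-8-(TBDPS-oxy)-2-[2-(1,3-dioxolan-2-yl)ethyl]-6-methylocta-2,6-dien-1-ol
Conditions: i-Bu2AlH, CH2Cl2, −78 °C; aqueous potassium sodium tartrate
Reagents that add atoms: none
Why: 1,2-Reduction of the enoate by i-Bu2AlH at −78 °C leaves the dioxolane, which keeps the second methylation site masked.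

Step 14
Reactants: 19 allylic alcohol acetal
Product: 21 allylic chloride acetal, tert-butyl{[(2E,6E)-7-(chloromethyl)-9-(1,3-dioxolan-2-yl)-3-methylnona-2,6-dien-1-yl]oxy}diphenylsilane, via allylic mesylate 20 (not isolated)
Conditions: MsCl, 2,4,6-collidine, LiCl, DMF, 0 °C
Reagents that add atoms: lithium chloride, [Li+].[Cl-]; methanesulfonyl chloride, CS(=O)(=O)Cl (chloride only)
Why: The same mesylation and SN2 chloride displacement as in step 9 applies, and the collidine buffer keeps the acetal safe.

Step 15
Reactants: 21 allylic chloride acetal; 15 methylmagnesium bromide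
Product: 22 (18R) acetal, tert-butyl{[(2E,6R)-9-(1,3-dioxolan-2-yl)-3,6-dimethyl-7-methylidenenon-2-en-1-yl]oxy}diphenylsilane
Conditions: CuBr·SMe2 (3 mol %), Lig (3.5 mol %), CH2Cl2, −78 °C; MeMgBr added slowly
Reagents that add atoms: none
Why: This is the copper-catalysed enantioselective SN2' methylation of step 10 at a single E allylic chloride of identical local structure to the C6/C7 site, so Lig should again direct methyl to the Re face and give R at C18, and the dioxolane is inert to the Grignard reagent at −78 °C.

Step 16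
Reactants: 22 (18R) acetal
Product: 23 (18R) aldehyde, (5R,8E)-10-(TBDPS-oxy)-5,8-dimethyl-4-methylidenedec-8-enal
Conditions: 1 M HCl, THF, 0 °C to rt
Reagents that add atoms: water, O
Why: Acetal hydrolysis in dilute aqueous acid is too mild to protonate the 1,1-disubstituted alkene or to cleave the TBDPS ether, and C18 is not α to the new carbonyl and cannot epimerise.

Step 17
Reactants: 23 (18R) aldehyde; 10 ethyl 2-(triphenylphosphoranylidene)propanoate
Product: 24 (18R) enoate, ethyl (2E,7R,10E)-12-(TBDPS-oxy)-2,7,10-trimethyl-6-methylidenedodeca-2,10-dienoate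
Conditions: toluene, 60 °C
Reagents that add atoms: none
Why: Base-free Wittig olefination with the stabilised α-methyl ylide gives the E enoate, as in step 7.

Step 18
Reactants: 24 (18R) enoate
Product: 25 (18R) allylic alcohol, (2E,7R,10E)-12-(TBDPS-oxy)-2,7,10-trimethyl-6-methylidenedodeca-2,10-dien-1-ol
Conditions: i-Bu2AlH, CH2Cl2, −78 °C; aqueous potassium sodium tartrate
Reagents that add atoms: none
Why: 1,2-Reduction of the enoate by i-Bu2AlH, as in step 8.

Step 19
Reactants: 25 (18R) allylic alcohol
Product: 27 (18R) allylic chloride, (2E,7R,10E)-1-chloro-12-(TBDPS-oxy)-2,7,10-trimethyl-6-methylidenedodeca-2,10-diene, via allylic mesylate 26 (not isolated)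
Conditions: MsCl, 2,4,6-collidine, LiCl, DMF, 0 °C
Reagents that add atoms: lithium chloride, [Li+].[Cl-]; methanesulfonyl chloride, CS(=O)(=O)Cl (chloride only)
Why: Mesylation and SN2 chloride displacement without allylic transposition, as in step 9.

Step 20
Reactants: 27 (18R) allylic chloride; 15 methylmagnesium bromide
Product: 28 right-half silyl ether, (3S,7R,10E)-12-(TBDPS-oxy)-2,3,7,10-tetramethyl-6-methylidenedodeca-1,10-diene (18R,22S in target numbering)
Conditions: CuBr·SMe2 (3 mol %), ent-Lig (3.5 mol %), CH2Cl2, −78 °C; MeMgBr added slowly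
Reagents that add atoms: none
Why: The same copper-catalysed enantioselective SN2' methylation with the mirror-image ligand should deliver methyl to the Si face and give S at C22, under catalyst control because the existing C18 centre is four bonds away from the reacting carbon.

Step 21
Reactants: 28 right-half silyl ether
Product: 29 right-half allylic alcohol, (2E,6R,10S)-3,6,10,11-tetramethyl-7-methylidenedodeca-2,11-dien-1-ol
Conditions: Bu4NF, THF, 0 °C to rt
Reagents that add atoms: none
Why: Fluoride-mediated desilylation, as in step 11.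

Step 22
Reactants: 29 right-half allylic alcohol
Product: 30 right-half allylic bromide, (2E,6R,10S)-1-bromo-3,6,10,11-tetramethyl-7-methylidenedodeca-2,11-diene
Conditions: CBr4, PPh3, CH2Cl2, 0 °C; used without storage
Reagents that add atoms: carbon tetrabromide, BrC(Br)(Br)Br
Why: Appel bromination of the primary allylic alcohol under neutral conditions, as in step 12.

Step 23
Reactants: 30 right-half allylic bromide
Product: 31 right-half allylic sulfone, {[(2E,6R,10S)-3,6,10,11-tetramethyl-7-methylidenedodeca-2,11-dien-1-yl]sulfonyl}benzene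
Conditions: PhSO2Na, DMF, 0 °C to rt
Reagents that add atoms: sodium benzenesulfinate, [Na+].[O-]S(=O)c1ccccc1
Why: The sulfinate anion alkylates at sulfur in an SN2 reaction with the primary allylic bromide, giving the sulfone with the E alkene unchanged.

Step 24
Reactants: 31 right-half allylic sulfone; 18 left-half allylic bromide
Product: 32 coupled C13 sulfone (3R,7R,10E,14E,18R,22S; both C13 epimers)
Conditions: n-BuLi, THF/DMPU, −78 °C; then 18, −78 to −40 °C
Reagents that add atoms: none
Why: Alkylation of the α-lithio allyl sulfone at its α-carbon by the primary allylic bromide (SN2, Biellmann-type coupling) forms C12–C13 with both trisubstituted alkenes in place, and the uncontrolled C13 centre disappears in step 25.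

Step 25
Reactants: 32 coupled C13 sulfone
Product: 33 hexaene, (3R,7R,10E,14E,18R,22S)-2,3,7,10,15,18,22,23-octamethyl-6,19-dimethylidenetetracosa-1,10,14,23-tetraene
Conditions: PdCl2(dppp) (cat.), LiBHEt3, THF, 0 °C
Reagents that add atoms: none
Why: In this palladium-catalysed reductive desulfonylation, zerovalent palladium formed in the flask ionises the allylic sulfone to a π-allyl complex and hydride is delivered to the less substituted terminus C13, so the C14=C15 alkene should stay in place with E geometry.

Step 26
Reactants: 33 hexaene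
Product: 34 target, (3R,7R,10S,11S,14S,15S,18R,22S)-10,11:14,15-diepoxy-2,3,7,10,15,18,22,23-octamethyl-6,19-dimethylidenetetracosa-1,23-diene
Conditions: L-fructose-derived Shi ketone (1,2:4,5-di-O-isopropylidene-β-L-erythro-2,3-hexodiulo-2,6-pyranose), KHSO5 (as Oxone), K2CO3, Bu4NHSO4, Na2B4O7/Na2EDTA buffer, MeCN/CH2(OMe)2, −5 to 0 °C; stopped before the 1,1-disubstituted alkenes react, under-oxidised material recycled
Reagents that add atoms: potassium peroxymonosulfate, [K+].[O-]S(=O)(=O)OO
Why: In the Shi epoxidation the chiral dioxirane transfers oxygen through a spiro transition state to E-trisubstituted alkenes, its best substrate class and more electron-rich than the four 1,1-disubstituted alkenes, and the L-configured ketone should attack the face that gives S,S at C10/C11 and at C14/C15, the trans oxirane geometry following from the E alkenes.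

**Compound list**

1 | geraniol, (2E)-3,7-dimethylocta-2,6-dien-1-ol | CC(C)=CCC/C(C)=C/CO | starting material
2 | geranyl TBDPS ether, tert-butyl{[(2E)-3,7-dimethylocta-2,6-dien-1-yl]oxy}diphenylsilane | CC(C)=CCC/C(C)=C/CO[Si](c1ccccc1)(c1ccccc1)C(C)(C)C | intermediate
3 | 6,7-epoxygeranyl TBDPS ether, tert-butyl{[(2E)-5-(3,3-dimethyloxiran-2-yl)-3-methylpent-2-en-1-yl]oxy}diphenylsilane (racemic) | CC1(C)OC1CC/C(C)=C/CO[Si](c1ccccc1)(c1ccccc1)C(C)(C)C | intermediate
4 | (4E)-6-(TBDPS-oxy)-4-methylhex-4-enal | O=CCC/C(C)=C/CO[Si](c1ccccc1)(c1ccccc1)C(C)(C)C | intermediate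
5 | triethyl phosphonoacetate | CCOC(=O)CP(=O)(OCC)OCC | starting material
6 | 2-(2-bromoethyl)-1,3-dioxolane | BrCCC1OCCO1 | starting material
7 | ethyl 2-(diethoxyphosphoryl)-4-(1,3-dioxolan-2-yl)butanoate (racemic) | CCOC(=O)C(CCC1OCCO1)P(=O)(OCC)OCC | intermediate
8 | ester acetal, ethyl (2E,6E)-8-(TBDPS-oxy)-2-[2-(1,3-dioxolan-2-yl)ethyl]-6-methylocta-2,6-dienoate | CCOC(=O)/C(CCC1OCCO1)=C/CC/C(C)=C/CO[Si](c1ccccc1)(c1ccccc1)C(C)(C)C | intermediate
9 | ester aldehyde, ethyl (2E,6E)-8-(TBDPS-oxy)-6-methyl-2-(3-oxopropyl)octa-2,6-dienoate | CCOC(=O)/C(CCC=O)=C/CC/C(C)=C/CO[Si](c1ccccc1)(c1ccccc1)C(C)(C)C | intermediate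
10 | ethyl 2-(triphenylphosphoranylidene)propanoate | CCOC(=O)C(C)=P(c1ccccc1)(c1ccccc1)c1ccccc1 | starting material
11 | diester, ethyl (2E,6E,10E)-6-(ethoxycarbonyl)-2,10-dimethyl-12-(TBDPS-oxy)dodeca-2,6,10-trienoate | CCOC(=O)/C(C)=C/CC/C(C(=O)OCC)=C\CC/C(C)=C/CO[Si](c1ccccc1)(c1ccccc1)C(C)(C)C | intermediate
12 | diol, (2E,6E,10E)-6-(hydroxymethyl)-2,10-dimethyl-12-(TBDPS-oxy)dodeca-2,6,10-trien-1-ol | OC/C(C)=C/CC/C(CO)=C\CC/C(C)=C/CO[Si](c1ccccc1)(c1ccccc1)C(C)(C)C | intermediate
13 | bis-mesylate of diol 12 | CS(=O)(=O)OC/C(C)=C/CC/C(COS(C)(=O)=O)=C\CC/C(C)=C/CO[Si](c1ccccc1)(c1ccccc1)C(C)(C)C | intermediate (not isolated)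
14 | bis(allylic chloride), (2E,6E,10E)-1-chloro-6-(chloromethyl)-2,10-dimethyl-12-(TBDPS-oxy)dodeca-2,6,10-triene | ClC/C(C)=C/CC/C(CCl)=C\CC/C(C)=C/CO[Si](c1ccccc1)(c1ccccc1)C(C)(C)C | intermediate
15 | methylmagnesium bromide | C[Mg]Br | starting material
16 | left-half silyl ether, (3R,7R,10E)-12-(TBDPS-oxy)-2,3,7,10-tetramethyl-6-methylidenedodeca-1,10-diene | C=C(C)[C@H](C)CCC(=C)[C@H](C)CC/C(C)=C/CO[Si](c1ccccc1)(c1ccccc1)C(C)(C)C | intermediate
17 | left-half allylic alcohol, (2E,6R,10R)-3,6,10,11-tetramethyl-7-methylidenedodeca-2,11-dien-1-ol | C=C(C)[C@H](C)CCC(=C)[C@H](C)CC/C(C)=C/CO | intermediate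
18 | left-half allylic bromide, (2E,6R,10R)-1-bromo-3,6,10,11-tetramethyl-7-methylidenedodeca-2,11-diene | C=C(C)[C@H](C)CCC(=C)[C@H](C)CC/C(C)=C/CBr | intermediate
19 | allylic alcohol acetal, (2E,6E)-8-(TBDPS-oxy)-2-[2-(1,3-dioxolan-2-yl)ethyl]-6-methylocta-2,6-dien-1-ol | OC/C(CCC1OCCO1)=C/CC/C(C)=C/CO[Si](c1ccccc1)(c1ccccc1)C(C)(C)C | intermediate
20 | allylic mesylate of 19 | CS(=O)(=O)OC/C(CCC1OCCO1)=C/CC/C(C)=C/CO[Si](c1ccccc1)(c1ccccc1)C(C)(C)C | intermediate (not isolated)
21 | allylic chloride acetal, tert-butyl{[(2E,6E)-7-(chloromethyl)-9-(1,3-dioxolan-2-yl)-3-methylnona-2,6-dien-1-yl]oxy}diphenylsilane | ClC/C(CCC1OCCO1)=C/CC/C(C)=C/CO[Si](c1ccccc1)(c1ccccc1)C(C)(C)C | intermediate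
22 | (18R) acetal, tert-butyl{[(2E,6R)-9-(1,3-dioxolan-2-yl)-3,6-dimethyl-7-methylidenenon-2-en-1-yl]oxy}diphenylsilane | C=C(CCC1OCCO1)[C@H](C)CC/C(C)=C/CO[Si](c1ccccc1)(c1ccccc1)C(C)(C)C | intermediate
23 | (18R) aldehyde, (5R,8E)-10-(TBDPS-oxy)-5,8-dimethyl-4-methylidenedec-8-enal | C=C(CCC=O)[C@H](C)CC/C(C)=C/CO[Si](c1ccccc1)(c1ccccc1)C(C)(C)C | intermediate
24 | (18R) enoate, ethyl (2E,7R,10E)-12-(TBDPS-oxy)-2,7,10-trimethyl-6-methylidenedodeca-2,10-dienoate | CCOC(=O)/C(C)=C/CCC(=C)[C@H](C)CC/C(C)=C/CO[Si](c1ccccc1)(c1ccccc1)C(C)(C)C | intermediate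
25 | (18R) allylic alcohol, (2E,7R,10E)-12-(TBDPS-oxy)-2,7,10-trimethyl-6-methylidenedodeca-2,10-dien-1-ol | OC/C(C)=C/CCC(=C)[C@H](C)CC/C(C)=C/CO[Si](c1ccccc1)(c1ccccc1)C(C)(C)C | intermediate
26 | allylic mesylate of 25 | CS(=O)(=O)OC/C(C)=C/CCC(=C)[C@H](C)CC/C(C)=C/CO[Si](c1ccccc1)(c1ccccc1)C(C)(C)C | intermediate (not isolated)
27 | (18R) allylic chloride, (2E,7R,10E)-1-chloro-12-(TBDPS-oxy)-2,7,10-trimethyl-6-methylidenedodeca-2,10-diene | ClC/C(C)=C/CCC(=C)[C@H](C)CC/C(C)=C/CO[Si](c1ccccc1)(c1ccccc1)C(C)(C)C | intermediate
28 | right-half silyl ether, (3S,7R,10E)-12-(TBDPS-oxy)-2,3,7,10-tetramethyl-6-methylidenedodeca-1,10-diene | C=C(C)[C@@H](C)CCC(=C)[C@H](C)CC/C(C)=C/CO[Si](c1ccccc1)(c1ccccc1)C(C)(C)C | intermediate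
29 | right-half allylic alcohol, (2E,6R,10S)-3,6,10,11-tetramethyl-7-methylidenedodeca-2,11-dien-1-ol | C=C(C)[C@@H](C)CCC(=C)[C@H](C)CC/C(C)=C/CO | intermediate
30 | right-half allylic bromide, (2E,6R,10S)-1-bromo-3,6,10,11-tetramethyl-7-methylidenedodeca-2,11-diene | C=C(C)[C@@H](C)CCC(=C)[C@H](C)CC/C(C)=C/CBr | intermediate
31 | right-half allylic sulfone, {[(2E,6R,10S)-3,6,10,11-tetramethyl-7-methylidenedodeca-2,11-dien-1-yl]sulfonyl}benzene | C=C(C)[C@@H](C)CCC(=C)[C@H](C)CC/C(C)=C/CS(=O)(=O)c1ccccc1 | intermediate
32 | coupled C13 sulfone, 13-(phenylsulfonyl) derivative of hexaene 33 (both C13 epimers) | C=C(C)[C@H](C)CCC(=C)[C@H](C)CC/C(C)=C/CC(S(=O)(=O)c1ccccc1)/C=C(C)/CC[C@@H](C)C(=C)CC[C@H](C)C(=C)C | intermediate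
33 | hexaene, (3R,7R,10E,14E,18R,22S)-2,3,7,10,15,18,22,23-octamethyl-6,19-dimethylidenetetracosa-1,10,14,23-tetraene | C=C(C)[C@H](C)CCC(=C)[C@H](C)CC/C(C)=C/CC/C=C(C)/CC[C@@H](C)C(=C)CC[C@H](C)C(=C)C | intermediate
34 | (3R,7R,10S,11S,14S,15S,18R,22S)-10,11:14,15-diepoxy-2,3,7,10,15,18,22,23-octamethyl-6,19-dimethylidenetetracosa-1,23-diene | C=C(C)[C@H](C)CCC(=C)[C@H](C)CC[C@]1(C)O[C@H]1CC[C@@H]1O[C@@]1(C)CC[C@@H](C)C(=C)CC[C@H](C)C(=C)C | target

**Step count and risks**

Total: 26 steps. Longest linear sequence: 18 steps (steps 1–3, 5, 13–26). The left half takes 14 steps in line (steps 1–3, 5–12, 24–26); step 4 is a one-step side branch.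

Steps most likely to fail:

1. Step 10 (double SN2' methylation). The two chloride sites may react at different rates: the C6/C7 site carries the larger 2-substituent. Forcing the slower site to completion may cost regioselectivity (direct SN2 leakage) or face selectivity, and stopping early would leave mono-methylated material that is hard to separate. The fallback forms one C–CH3 bond at a time on substrates that each carry a single allylic chloride. It sets out from ester acetal 8 and follows steps 13 to 19 through 19, 21, 22, 23, 24, 25 and 27; chloride 27 already has the R centre at the carbon that is C7 of the left half. Its methylation is then run with Lig in place of ent-Lig, which gives the (3R,7R) silyl ether, and the fallback comes back to the route at 16. No compound outside the list is made (F0).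

2. Step 26 (double Shi epoxidation). The four 1,1-disubstituted alkenes may be oxidised before both trisubstituted alkenes are consumed, giving a mixture of under- and over-epoxidised products. The fallback installs the left oxirane under hydroxyl direction, where no other alkene can react, and leaves only one undirected epoxidation, so less conversion has to be forced past the competing alkenes. It sets out from allylic alcohol 17. Sharpless asymmetric epoxidation (Ti(OiPr)4, L-(+)-diethyl tartrate, t-BuOOH, 4 Å molecular sieves, CH2Cl2, −20 °C) gives the left-half (10S,11S)-epoxy alcohol F1. Tf2O and 2,6-lutidine in CH2Cl2 at −78 °C convert it into the left-half epoxy triflate F2. F2 alkylates the lithio derivative of sulfone 31 (n-BuLi, THF, −78 °C) to the coupled epoxy sulfone F3. Sodium amalgam with Na2HPO4 in MeOH/THF at −20 °C removes the sulfone without opening the oxirane and gives the 10,11-monoepoxide pentaene F4. One Shi epoxidation under the conditions of step 26 then closes the second oxirane, and the fallback comes back to the route at 34.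

3. Step 5 (Horner–Wadsworth–Emmons olefination). E/Z control with an α-alkyl phosphonoacetate and an unbranched aldehyde may be poor and the isomers may co-elute; Z material carried forward would reach the methylation as the Z allylic chloride and give the wrong configuration at C7 and C18. The fallback forms the C6=C7 bond with a stabilised phosphorus ylide, which is reliably E-selective with aldehydes. It sets out from bromide 6 and aldehyde 4. NaI in acetone converts 6 into 2-(2-iodoethyl)-1,3-dioxolane F5. F5 alkylates commercial ethyl (triphenylphosphoranylidene)acetate in refluxing MeCN to [1-ethoxycarbonyl-3-(1,3-dioxolan-2-yl)propyl]triphenylphosphonium iodide F6. Aqueous NaOH/CH2Cl2 gives ethyl 4-(1,3-dioxolan-2-yl)-2-(triphenylphosphoranylidene)butanoate F7. Wittig reaction of F7 with 4 in toluene at 80 °C gives the E enoate, and the fallback comes back to the route at 8.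

Further compounds
F0 | step 10 | none | none
F1 | step 26 | left-half (10S,11S)-epoxy alcohol, [(2S,3S)-3-methyl-3-[(3R,7R)-3,7,8-trimethyl-4-methylidenenon-8-en-1-yl]oxiran-2-yl]methanol | C=C(C)[C@H](C)CCC(=C)[C@H](C)CC[C@]1(C)O[C@H]1CO
F2 | step 26 | left-half epoxy triflate, trifluoromethanesulfonate of F1 | C=C(C)[C@H](C)CCC(=C)[C@H](C)CC[C@]1(C)O[C@H]1COS(=O)(=O)C(F)(F)F
F3 | step 26 | coupled epoxy sulfone, 10,11-epoxide of 32 (both C13 epimers) | C=C(C)[C@H](C)CCC(=C)[C@H](C)CC[C@]1(C)O[C@H]1CC(S(=O)(=O)c1ccccc1)/C=C(C)/CC[C@@H](C)C(=C)CC[C@H](C)C(=C)C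
F4 | step 26 | 10,11-monoepoxide pentaene (3R,7R,10S,11S,14E,18R,22S) | C=C(C)[C@H](C)CCC(=C)[C@H](C)CC[C@]1(C)O[C@H]1CC/C=C(C)/CC[C@@H](C)C(=C)CC[C@H](C)C(=C)C
F5 | step 5 | 2-(2-iodoethyl)-1,3-dioxolane | ICCC1OCCO1
F6 | step 5 | [1-ethoxycarbonyl-3-(1,3-dioxolan-2-yl)propyl]triphenylphosphonium iodide | CCOC(=O)C(CCC1OCCO1)[P+](c1ccccc1)(c1ccccc1)c1ccccc1.[I-]
F7 | step 5 | ethyl 4-(1,3-dioxolan-2-yl)-2-(triphenylphosphoranylidene)butanoate | CCOC(=O)C(CCC1OCCO1)=P(c1ccccc1)(c1ccccc1)c1ccccc1
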